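Start from the substrate.

common to all: free catalyst 0.5 mol%; added ligand 2.3 mM
- violet: substrate 0.40 M; reagent 1.50 equiv; time 30 h; everything together in a closed stirred flask, run for 30 h
- grey: substrate 0.40 M (fed, over 24.0 h); reagent 1.50 equiv; time 30 h; all but substrate at the start; substrate goes in evenly over 24.0 h, the run ends at 30 h
- green: substrate 0.40 M; reagent 1.50 equiv (fed, over 24.0 h); time 30 h; a stirred flask in which reagent is dosed at a steady rate over 24.0 h without added volume, worked up at 30 h
- blue: substrate 0.40 M; reagent 1.50 equiv; one stirred flow tank at steady state, fed with the mixture as stated, mean residence time 30 h

* order of the set-ups by the amount of target at the outlet or at the end, in percent of the substrate put in, highest first (violet / grey / green / blue)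
* amount of target at the outlet or at the end, in percent of the substrate put in, violet
* amount of target at the outlet or at the end, in percent of the substrate put in, grey
* amount of target at the outlet or at the end, in percent of the substrate put in, green
* amount of target at the outlet or at the end, in percent of the substrate put in, blue

    substrate + catalyst intermediate B ⇌ catalyst intermediate C (K1 = 2.4 /M, k1 = 52 /M/h)
    catalyst intermediate C → catalyst intermediate D (k2 = 44 /h)
    catalyst intermediate A → by-product + catalyst intermediate B (k3 = 2600 /h)
    catalyst intermediate D ⇌ free catalyst + target (K4 = 0.44 M, k4 = 89 /h)
    free catalyst + added ligand ⇌ idle complex, settled at all times (K5 = 9600 /M)
    reagent + free catalyst → catalyst intermediate A (k6 = 4000 /M/h)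

In violet it is the limiting reagent, one equivalent against 1.50 equiv of reagent, so I write its balance and first ask which constants that balance needs well. In the round, catalyst intermediate B takes up substrate to give C, C turns into D, D releases target and free catalyst, free catalyst takes up reagent to give A, and A sheds by-product and returns to B. Added ligand holds free catalyst as idle complex.

Capture of free catalyst by reagent as charged, at 2400 /h, and the shedding of by-product, at 2600 /h, are both faster than the turn from C to D at 44 /h. So B is the resting state, those two constants drop out of the speed, and A holds hardly any of what C holds. The way back from free catalyst and target I drop. C falls back at 21.7 /h, slower than it goes on, but not negligibly so; with the equilibrium constant of that step held, the fall-back moves with the capture constant of substrate, so a relative error in the capture constant passes at 0.670 and one in the turn constant at 0.330. The speed constant is 34.8 /M/h.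

Loading and time multiply this in full, which gives my carried quantity, the reach: speed constant times catalyst charged times time, here 2.09. Against it stands the load, the catalyst parked as C, D and idle complex at full substrate, with reagent taken at its mid-conversion level of 0.400 M: 0.666. The ligand constants enter through the load, which is smaller than the reach, so they weigh less than loading and time.

The balance reads: logarithm of charged over left, plus load times fraction used, equals reach. Iterating gives 20.9 % of the substrate left in violet, so target 79.1 %. This closed form does not follow grey, green or blue, so I stop there.

The forecast gives violet > green > blue > grey, with violet 79.5 %, grey 60 %, green 75 % and blue 62 %, holding that “the batch run does best because it keeps substrate high”. The simulation gives violet > green > blue > grey, with violet 79.1 %, grey 59.3 %, green 73.5 % and blue 62.2 %, and violet ends with 20.9 % of its substrate left.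

The neighbouring flask is grey with substrate at 1.6 M, equivalents and loadings held. Catalyst grows with the charge, so the reach per hour becomes 0.279 /h, and the load per molar 1.30 /M. If the feed of 0.0667 M/h is consumed as it enters, substrate stands at 0.348 M when feeding ends. The remaining reach of 1.67 then leaves 5.73 % of the charge. That neighbouring flask ends with 5.68 % of its substrate left and target at 94.3 %.

The constants come from no measurement; the rest is arithmetic.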